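## The problem

The target is an ester of two flavan-3-ol-derived halves. The C3 hydroxyl of a western (−)-epicatechin acylates the C8 carboxyl of a benzotropolone (6-hydroxy-5-oxo-5H-benzo[7]annulene). The benzo ring of that benzotropolone is at the same time ring B of an eastern (2R,3R)-flavan-3-ol: C1 is bonded to the chromane C2, and C3 and C4 carry hydroxyls.

The four stereocentres are the cis C2/C3 pairs of the two chromanes. They sit in separate halves, cannot direct one another, and are best taken unchanged from (−)-epicatechin and (−)-epigallocatechin.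

The task is therefore constitutional: a fully unsaturated seven-membered ring with a carbonyl at C5, a hydroxyl at C6 and a carboxyl at C8 must be fused to the C4a–C9a edge of a crowded arene that carries a chiral benzylic ether.

Several groups will not survive rough treatment:
- The free polyphenol (nine phenolic or enolic hydroxyls) oxidises in base.
- Ring A of each flavan is a strong carbon nucleophile toward any electrophile.
- The chromane C2–O bond can open, with epimerisation, when the para hydroxyl of ring B is a free phenoxide at elevated temperature.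
- The tropolone and its ethers are attacked by hard nucleophiles, which speaks against ester hydrolysis once the ring exists.

The enabling feature is that C5 and C6 are adjacent oxygen-bearing carbons of like polarity, while the fusion carbons C4a and C9a are C3' and C2' of ring B. Epigallocatechin has a hydroxyl on C3' and a free position on C2' ortho to it. One carbon can be placed on each (phenol-directed formylation at C2', carbonylation of the derived triflate at C3'), and a reductive coupling of two aldehyde carbons then closes C5–C6.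

## Retrosynthesis

**Deprotection (22 from 21).** Target 22 is traced to its nona-O-benzyl ether 21. Benzyl is the only phenol protecting group in the route, so one hydrogenolysis frees both halves. No C–C or C–O bond of the skeleton is cut here; the forward step only has to spare the tropolone and the two chromane C2–O bonds.

**Oxidation level (21 from 19 via 20).** The tropolone 21 is two oxidation levels above the 5,6-diol 19. Cutting back to the diol removes the aromatic seven-membered ring and leaves two carbinols whose configuration is irrelevant. The forward double oxidation gives the 5,6-diketone 20, whose C7 methylene lies between a carbonyl and the C8=C9 alkene and should enolise at once to 21.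

**Key cut, C5–C6 (19 from 18).** Neighbouring cuts were weighed:
- C4a–C5 would call for an electrophilic acylation of the arene, which ring A would intercept.
- C6–C7 or C8–C9 by aldol or olefination would need an α-oxygenated aryl ketone chain that is harder to build than two aldehydes.
- C5–C6 joins two carbons that are both carbonyl carbons in the open form, so a pinacol coupling forms the bond without polarity inversion.

The precursor 18 is acyclic in the new ring and has no new stereocentres. The forward reaction must reduce two aldehydes in the presence of a conjugated ester and close a seven-membered ring faster than ketyls dimerise.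

**The two aldehydes (18 from 17 from 16).** The aliphatic aldehyde (C6) is kept as a dimethyl acetal until the last moment, because the free β,γ-unsaturated aldehyde enolises easily. The aryl aldehyde (C5) is traced to the aryl triflate 16 by palladium-catalysed formylation. This uses the ring B oxygen of epigallocatechin as the leaving group on the carbon that becomes C4a.

**C8=C9 (16 from 8 and 15).** A Horner–Wadsworth–Emmons disconnection divides the molecule into the eastern salicylaldehyde triflate 8 and the phosphonate 15. Phosphonate 15 carries C6, C7, C8, the carboxyl and the complete western flavan. Putting the epicatechin ester on the phosphonate, not on a late carboxylic acid, avoids a hydrolysis and an esterification on a base-sensitive tropolone and shortens the longest linear sequence. The forward reaction must give the E alkene, so that the aryl ring and the CH2 arm are cis.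

**Phosphonate arm (15 from 12 and 14).** Carbodiimide esterification joins acid 12 to tetra-O-benzylepicatechin 14, made from (−)-epicatechin 13. Acid 12 comes from ester 11, the alkylation product of triethyl phosphonoacetate 9 with bromoacetaldehyde dimethyl acetal 10. The sluggish alkylation is thus done on cheap material.

**Eastern aldehyde (8 from 7 from 6 from 4).** The triflate comes from phenol 7. The formyl group of 6 differentiates the two catechol hydroxyls of its precursor 4: the hydroxyl ortho to the aldehyde is chelated and the other is benzylated selectively. The formyl carbon itself is introduced ortho to the free C3' hydroxyl of 4 (through hydroxymethyl intermediate 5). C2' is the only position in the molecule ortho to a free phenol.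

**Oxygen differentiation (4 from 3 from 2 from 1).** Only a vicinal pair of ring B hydroxyls of (−)-epigallocatechin 1 can form a cyclic ketal. Ketal 2 is benzylated on all other oxygens (3) and the ketal is removed to give 4. The benzyl ether ends on one meta oxygen (future C3–O), and the catechol that is released holds the handle oxygen (C3') and the future C4–O.

## Roads not taken

**Alternative 1:** The cut is through ring C of the eastern flavan (O1–C8a, C4–C4a and O1–C2). In the forward step, 3,5-bis(benzyloxy)benzyne from silyl triflate A3 and CsF adds to the aldehyde of benzotropolone propenal A2. The benzoxete opens to an ortho-quinone methide, and oxa-6π closure gives the 2H-chromene A1.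
- Merits: it is convergent, the aryne–enal annulation is a known reaction type, and the benzotropolone could be built on a simple arene with no flavan present. It would avoid the six-step oxygen differentiation of epigallocatechin that the chosen plan needs, and in that respect it is better.
- Weak points: A1 is racemic at C2 and has no C3 oxygen. Hydroboration would give the 2,3-trans alcohol, so an oxidation–reduction inversion and a resolution (or an asymmetric method not yet at hand) are needed for a single enantiomer. The tropone ring of A2 is itself a good aryne partner. The synthesis of A2, that is the tropolone ring, is not addressed by the key step.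
- Comparison: the chosen plan has more protecting-group steps but buys in all four stereocentres and solves the seven-membered ring in its key step.

**Alternative 2:** The cut is on both sides of the ester carbonyl (C8–CO and CO–O3). In the forward step Pd(OAc)2 with Xantphos inserts CO into the C8–Br bond of bromide A5, and the acylpalladium is captured by alcohol 14 to give the perbenzylated target A4.
- Merits: it is the most convergent endgame possible, with no carboxylic acid intermediate, and the western flavan is carried through only two steps. As an endgame it is better than carrying the western half through six steps as the chosen plan does.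
- Weak points: the nucleophile is a hindered secondary alcohol used near stoichiometry, where alkoxycarbonylation usually relies on excess alcohol. Competing β-hydride elimination from the palladium alkoxide and hydrodebromination are likely. The 2-benzyloxytropone is electrophilic toward alkoxide. A5 still needs a tropolone ring synthesis on the flavan and a C8 bromide, so the central problem is moved, not solved.
- Comparison: the chosen plan forms the same ester by carbodiimide acylation with a phosphonoacetic acid, one of the most reliable ways to acylate a hindered alcohol, and needs no palladium chemistry on a tropolone.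

**Alternative 3:** The cut is at C7–C8 and C8–C9, a one-carbon insertion. In the forward step ethyl diazoacetate with Rh2(OAc)4 cyclopropanates the styrenyl alkene of quinone monoketal A7, and BF3·OEt2 opens the cyclopropane to the benzotropolone ester A6.
- Merits: the seven-membered ring, the C8 ester and the C5/C6 oxygens arise in one pot from a naphthalene, with no medium-ring closure and no sensitive dialdehyde. For the core alone it is shorter and probably more robust than the pinacol route.
- Weak points: A6 carries a bromide where the eastern flavan must be. The whole chromane with its cis-(2R,3R) pair would have to be built afterwards from an aryl bromide on a nucleophile-sensitive tropolone: cross-coupling, ring construction and asymmetric oxygenation, with reagent control of both stereocentres. The carbenoid could also attack benzylic C–H bonds and electron-rich arenes.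
- Comparison: the chosen plan keeps the chiral flavan intact from the start, makes no stereocentre, and puts its extra steps into routine phenol chemistry.

Key step: step 14

Assumption on numbering and stereochemistry: primed locants are ring B of the eastern flavan (the two meta positions of ring B in 1 are equivalent; the formyl carbon is placed on C2' and the handle oxygen is O3'). From 16 on, C2' is C9a and C3' is C4a of the benzo[7]annulene. Compounds 11 and 12 are racemic, 15 is a pair of epimers at the phosphorus-bearing carbon and 19 a mixture of C5/C6 diastereomers; these centres become sp2 in steps 11 and 15.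

## Route

Step 1
Reactants: 1 (−)-epigallocatechin
Product: 2 3',4'-O-(diphenylmethylene)epigallocatechin
Conditions: Ph2CCl2, K2CO3, MeCN, Ar, rt
Reagents that add atoms: dichlorodiphenylmethane, ClC(Cl)(c1ccccc1)c1ccccc1
Why: Ketalisation of a vicinal diphenol; only two adjacent ring B hydroxyls can close the 1,3-benzodioxole, so O3'/O4' are tied up and one meta hydroxyl stays free, while the meta-disposed ring A phenols cannot form a cyclic ketal and are returned on work-up.

Step 2
Reactants: 2 3',4'-O-(diphenylmethylene)epigallocatechin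
Product: 3 3,5,7,5'-tetra-O-benzyl-3',4'-O-(diphenylmethylene)epigallocatechin
Conditions: NaH, BnBr, Bu4NI (cat.), DMF, −20 °C to rt
Reagents that add atoms: benzyl bromide, BrCc1ccccc1
Why: Williamson etherification of the three phenoxides and the C3 alkoxide; the ketal is inert to base, and with O4' blocked ring C cannot open through a quinone methide, so C2 keeps its configuration.

Step 3
Reactants: 3 3,5,7,5'-tetra-O-benzyl-3',4'-O-(diphenylmethylene)epigallocatechin
Product: 4 3,5,7,5'-tetra-O-benzylepigallocatechin (free 3',4'-catechol)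
Conditions: AcOH–H2O (4:1), 90 °C
Reagents that add atoms: none
Why: Acid hydrolysis of the diaryl ketal with release of benzophenone; benzyl ethers and the chromane should tolerate hot aqueous acetic acid.

Step 4
Reactants: 4 3,5,7,5'-tetra-O-benzylepigallocatechin
Product: 6 2'-formyl-3,5,7,5'-tetra-O-benzylepigallocatechin, via 2'-hydroxymethyl catechol 5 (not isolated)
Conditions: MgCl2, Et3N, (CH2O)n, THF, 60 °C
Reagents that add atoms: paraformaldehyde (as formaldehyde), C=O
Why: Magnesium phenoxide-directed ortho-formylation; formaldehyde held on the magnesium phenoxide attacks only a position ortho to a free hydroxyl, and C2' is the single such position (C5' is etherified, ring A has no free phenol). The hydroxymethyl intermediate 5 is oxidised in the flask by hydride transfer to a second formaldehyde.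

Step 5
Reactants: 6 2'-formyl-3,5,7,5'-tetra-O-benzylepigallocatechin
Product: 7 3,4-bis(benzyloxy)-2-hydroxy-6-[(2R,3R)-3,5,7-tris(benzyloxy)chroman-2-yl]benzaldehyde
Conditions: NaH (2.2 equiv), DMSO–THF, rt; BnBr (1.0 equiv)
Reagents that add atoms: benzyl bromide, BrCc1ccccc1
Why: Regioselective Williamson etherification of a 2,3-dihydroxybenzaldehyde dianion; the phenoxide ortho to the formyl group is chelated and conjugated to the carbonyl, so the more basic O4' oxide takes the single equivalent of benzyl bromide.

Step 6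
Reactants: 7 3,4-bis(benzyloxy)-2-hydroxy-6-[(2R,3R)-3,5,7-tris(benzyloxy)chroman-2-yl]benzaldehyde
Product: 8 2,3-bis(benzyloxy)-6-formyl-5-[(2R,3R)-3,5,7-tris(benzyloxy)chroman-2-yl]phenyl trifluoromethanesulfonate
Conditions: Tf2O, pyridine, CH2Cl2, −10 to 0 °C
Reagents that add atoms: triflic anhydride, FC(F)(F)S(=O)(=O)OS(=O)(=O)C(F)(F)F
Why: O-Sulfonylation of the salicylaldehyde hydroxyl; it turns O3' into a leaving group for palladium on the carbon that becomes C4a.

Step 7
Reactants: 9 triethyl phosphonoacetate; 10 bromoacetaldehyde dimethyl acetal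
Product: 11 ethyl 2-(diethoxyphosphoryl)-4,4-dimethoxybutanoate (racemic)
Conditions: NaH, DMF, 0 °C; then 10, NaI (cat.), 80 °C
Reagents that add atoms: none
Why: SN2 C-alkylation of the sodium phosphonoacetate anion; the α-alkoxy bromide is slow, hence iodide catalysis and heat, and the product is less acidic than 9, which keeps dialkylation minor.

Step 8
Reactants: 11 ethyl 2-(diethoxyphosphoryl)-4,4-dimethoxybutanoate
Product: 12 2-(diethoxyphosphoryl)-4,4-dimethoxybutanoic acid (racemic)
Conditions: KOH (1.05 equiv), EtOH–H2O, 0 °C to rt; cold aq. KHSO4 to pH 4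
Reagents that add atoms: potassium hydroxide, [K+].[OH-]
Why: Saponification of the carboxylic ester by one equivalent of hydroxide, to which diethyl phosphonate esters are inert; brief cold acidification to pH 4 spares the dimethyl acetal.

Step 9
Reactants: 13 (−)-epicatechin
Product: 14 5,7,3',4'-tetra-O-benzylepicatechin
Conditions: BnBr (4.4 equiv), K2CO3, DMF, Ar, 0 °C to rt
Reagents that add atoms: benzyl bromide, BrCc1ccccc1
Why: Williamson etherification of the four phenols; carbonate does not deprotonate the secondary alcohol, which stays free for acylation.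

Step 10
Reactants: 12 2-(diethoxyphosphoryl)-4,4-dimethoxybutanoic acid; 14 5,7,3',4'-tetra-O-benzylepicatechin
Product: 15 5,7,3',4'-tetra-O-benzylepicatechin-3-yl 2-(diethoxyphosphoryl)-4,4-dimethoxybutanoate (two epimers)
Conditions: DCC, DMAP (cat.), CH2Cl2, 0 °C to rt
Reagents that add atoms: none
Why: Steglich esterification; phosphonoacetic acids acylate even hindered secondary alcohols readily under carbodiimide activation, and the C3–O bond of 14 is not broken, so its configuration is retained.

Step 11
Reactants: 8 2,3-bis(benzyloxy)-6-formyl-5-[(2R,3R)-3,5,7-tris(benzyloxy)chroman-2-yl]phenyl trifluoromethanesulfonate; 15 5,7,3',4'-tetra-O-benzylepicatechin-3-yl 2-(diethoxyphosphoryl)-4,4-dimethoxybutanoate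
Product: 16 5,7,3',4'-tetra-O-benzylepicatechin-3-yl (E)-3-{3,4-bis(benzyloxy)-2-(triflyloxy)-6-[(2R,3R)-3,5,7-tris(benzyloxy)chroman-2-yl]phenyl}-2-(2,2-dimethoxyethyl)acrylate
Conditions: NaH, THF, 0 °C; then 8, rt to 45 °C
Reagents that add atoms: none
Why: Horner–Wadsworth–Emmons olefination forming C8=C9; reversible addition and syn-elimination of phosphate place the ester trans to the aryl group (E), the geometry that holds the aryl ring and the CH2CH(OMe)2 arm cis for ring closure. The ortho triflate raises the electrophilicity of the flanked aldehyde.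

Step 12
Reactants: 16 the (E)-acrylate triflate
Product: 17 5,7,3',4'-tetra-O-benzylepicatechin-3-yl (E)-3-{3,4-bis(benzyloxy)-2-formyl-6-[(2R,3R)-3,5,7-tris(benzyloxy)chroman-2-yl]phenyl}-2-(2,2-dimethoxyethyl)acrylate
Conditions: Pd(OAc)2 (10 mol%), dppp, CO (1 atm), Et3SiH, Et3N, DMF, 70 °C
Reagents that add atoms: carbon monoxide, [C-]#[O+]
Why: Palladium-catalysed reductive carbonylation of an aryl triflate (oxidative addition, CO insertion, hydride transfer from the silane to the acylpalladium); it puts the C5 carbon on C4a. The CO atmosphere and the aprotic medium should keep the benzyl ethers and the trisubstituted enoate from reduction.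

Step 13
Reactants: 17 the aryl aldehyde acetal
Product: 18 5,7,3',4'-tetra-O-benzylepicatechin-3-yl (E)-3-{3,4-bis(benzyloxy)-2-formyl-6-[(2R,3R)-3,5,7-tris(benzyloxy)chroman-2-yl]phenyl}-2-(2-oxoethyl)acrylate
Conditions: Et3SiOTf, 2,4,6-collidine, CH2Cl2, 0 °C; then H2O, 0 °C; used crude at once
Reagents that add atoms: water, O
Why: Non-acidic cleavage of a dimethyl acetal by a silyl triflate with a hindered pyridine base; the aldehyde appears only on the aqueous quench, in a collidine/collidinium buffer at 0 °C. This limits enolisation of the β,γ-unsaturated aldehyde, which could otherwise condense onto the neighbouring aryl aldehyde.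

Step 14
Reactants: 18 the dialdehyde
Product: 19 5,7,3',4'-tetra-O-benzylepicatechin-3-yl 3,4-bis(benzyloxy)-5,6-dihydroxy-1-[(2R,3R)-3,5,7-tris(benzyloxy)chroman-2-yl]-6,7-dihydro-5H-benzo[7]annulene-8-carboxylate (C5/C6 diastereomers)
Conditions: SmI2 (3 equiv, 0.1 M in THF), THF, −78 to −20 °C, slow addition of 18 (final 0.005 M); aq. NH4Cl
Reagents that add atoms: none
Why: Intramolecular pinacol coupling of a dialdehyde; the closest known reaction type is the SmI2-mediated cyclisation of dialdehydes to cyclic 1,2-diols. Single-electron transfer from divalent samarium reduces the more easily reduced aryl aldehyde to a samarium-bound ketyl at C5; the aliphatic aldehyde, held close by coordination to the oxophilic trivalent samarium, is attacked at C6 by the ketyl carbon, and a second electron transfer gives the samarium diolate, which is protonated on work-up. The seven-membered ring closes in the 7-exo mode onto the C6 carbonyl and has only two freely rotating atoms (C6 and C7), because the arene and the (E)-alkene hold C5 and C7 on the same side. The two new stereocentres (C5, C6) are expected cis from the samarium-bridged transition state, without useful bias from the remote flavan; they are left uncontrolled on purpose because both carbinols are oxidised in step 15. The selectivity needed is for the two aldehydes over the cinnamate-type ester and the benzyl ethers, secured by SmI2 in THF without HMPA or proton donors, under which conjugated esters are reduced far more slowly than aldehydes; ketyl–olefin cyclisation is excluded by geometry, since attack on C9 or C8 would give a four-membered or a 5-endo ring. Slow addition of 18 to excess reagent at high dilution favours ring closure over ketyl dimerisation.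

Step 15
Reactants: 19 the 5,6-diol
Product: 21 5,7,3',4'-tetra-O-benzylepicatechin-3-yl 3,4-bis(benzyloxy)-6-hydroxy-5-oxo-1-[(2R,3R)-3,5,7-tris(benzyloxy)chroman-2-yl]-5H-benzo[7]annulene-8-carboxylate, via 5,6-diketone 20 (not isolated)
Conditions: DMSO, (CF3CO)2O, CH2Cl2, −78 °C; Et3N, −78 °C to rt; aq. NaH2PO4
Reagents that add atoms: none
Why: Double Swern-type oxidation of a 1,2-diol, which gives the 1,2-dione without C–C cleavage; in diketone 20 the C7 methylene lies between the C6 carbonyl and the C8=C9 alkene and enolises to the aromatic tropolone. Both diol diastereomers converge on 21.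

Step 16
Reactants: 21 the nona-O-benzyl tropolone ester
Product: 22 the target, 3-O-epicatechin ester of the eastern benzotropolone acid
Conditions: H2 (1 atm), Pd(OH)2 on carbon, THF–MeOH, rt; filtration under Ar
Reagents that add atoms: none
Why: Hydrogenolysis of nine benzyl aryl/alkyl ethers; the ester, the aromatic tropolone and the chromane C2–O bonds are expected to survive at one atmosphere and room temperature. No stereocentre is touched.

## Compound list

1 | (−)-epigallocatechin | O[C@@H]1Cc2c(O)cc(O)cc2O[C@@H]1c1cc(O)c(O)c(O)c1 | starting material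
2 | 3',4'-O-(diphenylmethylene)epigallocatechin | O[C@@H]1Cc2c(O)cc(O)cc2O[C@@H]1c1cc(O)c2OC(c3ccccc3)(c3ccccc3)Oc2c1 | intermediate
3 | 3,5,7,5'-tetra-O-benzyl-3',4'-O-(diphenylmethylene)epigallocatechin | O(Cc1ccccc1)[C@@H]1Cc2c(OCc3ccccc3)cc(OCc3ccccc3)cc2O[C@@H]1c1cc(OCc2ccccc2)c2OC(c3ccccc3)(c3ccccc3)Oc2c1 | intermediate
4 | 3,5,7,5'-tetra-O-benzylepigallocatechin (free 3',4'-catechol) | O(Cc1ccccc1)[C@@H]1Cc2c(OCc3ccccc3)cc(OCc3ccccc3)cc2O[C@@H]1c1cc(OCc2ccccc2)c(O)c(O)c1 | intermediate
5 | 2'-(hydroxymethyl)-3,5,7,5'-tetra-O-benzylepigallocatechin (not isolated) | O(Cc1ccccc1)[C@@H]1Cc2c(OCc3ccccc3)cc(OCc3ccccc3)cc2O[C@@H]1c1cc(OCc2ccccc2)c(O)c(O)c1CO | intermediate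
6 | 2'-formyl-3,5,7,5'-tetra-O-benzylepigallocatechin [4-(benzyloxy)-2,3-dihydroxy-6-[(2R,3R)-3,5,7-tris(benzyloxy)chroman-2-yl]benzaldehyde] | O(Cc1ccccc1)[C@@H]1Cc2c(OCc3ccccc3)cc(OCc3ccccc3)cc2O[C@@H]1c1cc(OCc2ccccc2)c(O)c(O)c1C=O | intermediate
7 | 3,4-bis(benzyloxy)-2-hydroxy-6-[(2R,3R)-3,5,7-tris(benzyloxy)chroman-2-yl]benzaldehyde | O(Cc1ccccc1)[C@@H]1Cc2c(OCc3ccccc3)cc(OCc3ccccc3)cc2O[C@@H]1c1cc(OCc2ccccc2)c(OCc2ccccc2)c(O)c1C=O | intermediate
8 | 2,3-bis(benzyloxy)-6-formyl-5-[(2R,3R)-3,5,7-tris(benzyloxy)chroman-2-yl]phenyl trifluoromethanesulfonate | O(Cc1ccccc1)[C@@H]1Cc2c(OCc3ccccc3)cc(OCc3ccccc3)cc2O[C@@H]1c1cc(OCc2ccccc2)c(OCc2ccccc2)c(OS(=O)(=O)C(F)(F)F)c1C=O | intermediate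
9 | triethyl phosphonoacetate | CCOC(=O)CP(=O)(OCC)OCC | starting material
10 | bromoacetaldehyde dimethyl acetal | COC(CBr)OC | starting material
11 | ethyl 2-(diethoxyphosphoryl)-4,4-dimethoxybutanoate (racemic) | CCOC(=O)C(CC(OC)OC)P(=O)(OCC)OCC | intermediate
12 | 2-(diethoxyphosphoryl)-4,4-dimethoxybutanoic acid (racemic) | OC(=O)C(CC(OC)OC)P(=O)(OCC)OCC | intermediate
13 | (−)-epicatechin | O[C@@H]1Cc2c(O)cc(O)cc2O[C@@H]1c1ccc(O)c(O)c1 | starting material
14 | 5,7,3',4'-tetra-O-benzylepicatechin | O[C@@H]1Cc2c(OCc3ccccc3)cc(OCc3ccccc3)cc2O[C@@H]1c1ccc(OCc2ccccc2)c(OCc2ccccc2)c1 | intermediate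
15 | 5,7,3',4'-tetra-O-benzylepicatechin-3-yl 2-(diethoxyphosphoryl)-4,4-dimethoxybutanoate (two epimers at the phosphorus-bearing carbon) | CCOP(=O)(OCC)C(CC(OC)OC)C(=O)O[C@@H]1Cc2c(OCc3ccccc3)cc(OCc3ccccc3)cc2O[C@@H]1c1ccc(OCc2ccccc2)c(OCc2ccccc2)c1 | intermediate
16 | 5,7,3',4'-tetra-O-benzylepicatechin-3-yl (E)-3-{3,4-bis(benzyloxy)-2-(triflyloxy)-6-[(2R,3R)-3,5,7-tris(benzyloxy)chroman-2-yl]phenyl}-2-(2,2-dimethoxyethyl)acrylate | COC(OC)C/C(C(=O)O[C@@H]1Cc2c(OCc3ccccc3)cc(OCc3ccccc3)cc2O[C@@H]1c1ccc(OCc2ccccc2)c(OCc2ccccc2)c1)=C\c1c(OS(=O)(=O)C(F)(F)F)c(OCc2ccccc2)c(OCc2ccccc2)cc1[C@H]1Oc2cc(OCc3ccccc3)cc(OCc3ccccc3)c2C[C@H]1OCc1ccccc1 | intermediate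
17 | 5,7,3',4'-tetra-O-benzylepicatechin-3-yl (E)-3-{3,4-bis(benzyloxy)-2-formyl-6-[(2R,3R)-3,5,7-tris(benzyloxy)chroman-2-yl]phenyl}-2-(2,2-dimethoxyethyl)acrylate | COC(OC)C/C(C(=O)O[C@@H]1Cc2c(OCc3ccccc3)cc(OCc3ccccc3)cc2O[C@@H]1c1ccc(OCc2ccccc2)c(OCc2ccccc2)c1)=C\c1c(C=O)c(OCc2ccccc2)c(OCc2ccccc2)cc1[C@H]1Oc2cc(OCc3ccccc3)cc(OCc3ccccc3)c2C[C@H]1OCc1ccccc1 | intermediate
18 | 5,7,3',4'-tetra-O-benzylepicatechin-3-yl (E)-3-{3,4-bis(benzyloxy)-2-formyl-6-[(2R,3R)-3,5,7-tris(benzyloxy)chroman-2-yl]phenyl}-2-(2-oxoethyl)acrylate (key-step precursor) | O=CC/C(C(=O)O[C@@H]1Cc2c(OCc3ccccc3)cc(OCc3ccccc3)cc2O[C@@H]1c1ccc(OCc2ccccc2)c(OCc2ccccc2)c1)=C\c1c(C=O)c(OCc2ccccc2)c(OCc2ccccc2)cc1[C@H]1Oc2cc(OCc3ccccc3)cc(OCc3ccccc3)c2C[C@H]1OCc1ccccc1 | intermediate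
19 | 5,7,3',4'-tetra-O-benzylepicatechin-3-yl 3,4-bis(benzyloxy)-5,6-dihydroxy-1-[(2R,3R)-3,5,7-tris(benzyloxy)chroman-2-yl]-6,7-dihydro-5H-benzo[7]annulene-8-carboxylate (C5/C6 unassigned; key-step product) | O=C(O[C@@H]1Cc2c(OCc3ccccc3)cc(OCc3ccccc3)cc2O[C@@H]1c1ccc(OCc2ccccc2)c(OCc2ccccc2)c1)C1=Cc2c([C@H]3Oc4cc(OCc5ccccc5)cc(OCc5ccccc5)c4C[C@H]3OCc3ccccc3)cc(OCc3ccccc3)c(OCc3ccccc3)c2C(O)C(O)C1 | intermediate
20 | 5,7,3',4'-tetra-O-benzylepicatechin-3-yl 3,4-bis(benzyloxy)-5,6-dioxo-1-[(2R,3R)-3,5,7-tris(benzyloxy)chroman-2-yl]-6,7-dihydro-5H-benzo[7]annulene-8-carboxylate (not isolated) | O=C(O[C@@H]1Cc2c(OCc3ccccc3)cc(OCc3ccccc3)cc2O[C@@H]1c1ccc(OCc2ccccc2)c(OCc2ccccc2)c1)C1=Cc2c([C@H]3Oc4cc(OCc5ccccc5)cc(OCc5ccccc5)c4C[C@H]3OCc3ccccc3)cc(OCc3ccccc3)c(OCc3ccccc3)c2C(=O)C(=O)C1 | intermediate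
21 | 5,7,3',4'-tetra-O-benzylepicatechin-3-yl 3,4-bis(benzyloxy)-6-hydroxy-5-oxo-1-[(2R,3R)-3,5,7-tris(benzyloxy)chroman-2-yl]-5H-benzo[7]annulene-8-carboxylate | O=C(O[C@@H]1Cc2c(OCc3ccccc3)cc(OCc3ccccc3)cc2O[C@@H]1c1ccc(OCc2ccccc2)c(OCc2ccccc2)c1)C1=Cc2c([C@H]3Oc4cc(OCc5ccccc5)cc(OCc5ccccc5)c4C[C@H]3OCc3ccccc3)cc(OCc3ccccc3)c(OCc3ccccc3)c2C(=O)C(O)=C1 | intermediate
22 | CNP0191307.2: (2R,3R)-2-(3,4-dihydroxyphenyl)-5,7-dihydroxychroman-3-yl 3,4,6-trihydroxy-5-oxo-1-[(2R,3R)-3,5,7-trihydroxychroman-2-yl]-5H-benzo[7]annulene-8-carboxylate | O=C(O[C@@H]1Cc2c(O)cc(O)cc2O[C@@H]1c1ccc(O)c(O)c1)c1cc(O)c(=O)c2c(O)c(O)cc([C@H]3Oc4cc(O)cc(O)c4C[C@H]3O)c2c1 | target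

## Step count and risks

Total: 16 steps. Longest linear sequence: 12 steps (1 to 22 through steps 1–6 and 11–16). The phosphonate arm (steps 7, 8, 10) and the epicatechin arm (step 9) join at steps 10 and 11.

**Step 14 (key step).**
- What may go wrong: intermolecular coupling of the long-lived aryl ketyl, or its simple reduction to the benzylic alcohol, may outrun the seven-membered closure. The dialdehyde may also be lost by enolisation before it meets the reductant.
- Why: aryl ketyls dimerise very quickly, and 7-exo closure is slower than the five- and six-membered cases on which the method is best documented.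
- Fallback (ring closure by metathesis in place of reductive coupling), from 18 back to 19: non-basic Takai–Lombardo methylenation of both aldehydes (Zn, CH2Br2, TiCl4, THF) gives the vinyl/allyl triene F1. Ring-closing metathesis with the second-generation Grubbs catalyst (CH2Cl2, 40 °C) forms C5=C6 in the 7H-benzo[7]annulene ester F2. OsO4 (cat.) with N-methylmorpholine N-oxide dihydroxylates the cis-disubstituted C5=C6 alkene in preference to the trisubstituted, ester-conjugated C8=C9 alkene and gives 19 as the cis-diol.

**Step 13.**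
- What may go wrong: enolisation of the β,γ-unsaturated aldehyde at C7, followed by migration of the alkene into conjugation or by intramolecular aldol attack on the ortho formyl group with dehydration.
- Why: the C7 hydrogens are doubly activated and the aldol pathway ends in an aromatic naphthalene.
- Fallback (the aryl aldehyde is masked as a vinyl group while the acetal is opened), from 16 back to 18: Stille coupling with tributyl(vinyl)stannane (Pd(PPh3)4, LiCl, dioxane, 90 °C) gives the vinylarene acetal F3. Aqueous trifluoroacetic acid at 0 °C opens the acetal to the vinylarene aldehyde F4, where no aryl aldehyde is present to trap an enol. Lemieux–Johnson cleavage of the terminal vinyl group (OsO4 cat., NaIO4, 2,6-lutidine, dioxane–H2O) then releases the aryl aldehyde under buffered conditions and gives 18 for immediate use. This detour also bypasses step 12.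

**Step 12.**
- What may go wrong: hydride transfer to the arylpalladium before CO insertion (hydrodetriflation) at the doubly ortho-substituted carbon, or conjugate reduction of the enoate by a palladium hydride.
- Why: the reductant and CO compete for the same intermediate at a hindered site.
- Fallback (CO insertion and reduction are separated), from 16 back to 17: aminocarbonylation (Pd(OAc)2, Xantphos, CO, N,O-dimethylhydroxylamine hydrochloride, Et3N, toluene, 90 °C) gives the Weinreb amide F5. Cp2Zr(H)Cl in THF at rt reduces the amide, and not the ester, to the aldehyde 17.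

**Step 11.**
- What may go wrong: slow addition of the branched phosphonate anion to an aldehyde flanked by the triflate and the chromane, and erosion of E selectivity. The Z isomer cannot cyclise in step 14.
- Why: both partners are hindered, and trisubstituted alkenes form less selectively than disubstituted ones.
- Fallback (aldol addition and thermodynamic elimination in place of the olefination), from 14 and 8 back to 16: 14 is acylated (DCC, DMAP) with 4,4-dimethoxybutanoic acid F6, obtained by saponification of commercial methyl 4,4-dimethoxybutanoate, to give tetra-O-benzylepicatechin-3-yl 4,4-dimethoxybutanoate F7. Its lithium enolate (LiN(iPr)2, THF, −78 °C) adds to 8 to give the β-hydroxy ester F8. Mesylation (MsCl, Et3N) and E1cB elimination with DBU give the more stable E alkene 16.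

**Step 4.**
- What may go wrong: sluggish formylation because the catechol chelates magnesium, and opening of ring C (loss of the C2 configuration) through the free 4'-phenoxide on prolonged heating.
- Why: the method is best established for monophenols, and the 4'-oxygen is para to the benzylic C2.
- Fallback (formylation of a monophenol whose 4'-oxygen is already benzylated), from 4 back to 7: pivaloylation of the less hindered 3'-hydroxyl (PivCl, Et3N, −20 °C) gives the 3'-O-pivalate F9. Mitsunobu benzylation of the 4'-hydroxyl (BnOH, PPh3, diisopropyl azodicarboxylate) gives the 4'-O-benzyl pivalate F10. Methanolysis (K2CO3, MeOH) gives the 3'-monophenol F11. The same MgCl2/Et3N/paraformaldehyde formylation, now on a 2-alkoxyphenol, gives 7 directly.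

Further compounds
F1 | step 14 | 5,7,3',4'-tetra-O-benzylepicatechin-3-yl (E)-2-allyl-3-{3,4-bis(benzyloxy)-2-vinyl-6-[(2R,3R)-3,5,7-tris(benzyloxy)chroman-2-yl]phenyl}acrylate | C=CC/C(C(=O)O[C@@H]1Cc2c(OCc3ccccc3)cc(OCc3ccccc3)cc2O[C@@H]1c1ccc(OCc2ccccc2)c(OCc2ccccc2)c1)=C\c1c(C=C)c(OCc2ccccc2)c(OCc2ccccc2)cc1[C@H]1Oc2cc(OCc3ccccc3)cc(OCc3ccccc3)c2C[C@H]1OCc1ccccc1
F2 | step 14 | 5,7,3',4'-tetra-O-benzylepicatechin-3-yl 3,4-bis(benzyloxy)-1-[(2R,3R)-3,5,7-tris(benzyloxy)chroman-2-yl]-7H-benzo[7]annulene-8-carboxylate | O=C(O[C@@H]1Cc2c(OCc3ccccc3)cc(OCc3ccccc3)cc2O[C@@H]1c1ccc(OCc2ccccc2)c(OCc2ccccc2)c1)C1=Cc2c([C@H]3Oc4cc(OCc5ccccc5)cc(OCc5ccccc5)c4C[C@H]3OCc3ccccc3)cc(OCc3ccccc3)c(OCc3ccccc3)c2C=CC1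
F3 | step 13 | 5,7,3',4'-tetra-O-benzylepicatechin-3-yl (E)-3-{3,4-bis(benzyloxy)-2-vinyl-6-[(2R,3R)-3,5,7-tris(benzyloxy)chroman-2-yl]phenyl}-2-(2,2-dimethoxyethyl)acrylate | COC(OC)C/C(C(=O)O[C@@H]1Cc2c(OCc3ccccc3)cc(OCc3ccccc3)cc2O[C@@H]1c1ccc(OCc2ccccc2)c(OCc2ccccc2)c1)=C\c1c(C=C)c(OCc2ccccc2)c(OCc2ccccc2)cc1[C@H]1Oc2cc(OCc3ccccc3)cc(OCc3ccccc3)c2C[C@H]1OCc1ccccc1
F4 | step 13 | 5,7,3',4'-tetra-O-benzylepicatechin-3-yl (E)-3-{3,4-bis(benzyloxy)-2-vinyl-6-[(2R,3R)-3,5,7-tris(benzyloxy)chroman-2-yl]phenyl}-2-(2-oxoethyl)acrylate | O=CC/C(C(=O)O[C@@H]1Cc2c(OCc3ccccc3)cc(OCc3ccccc3)cc2O[C@@H]1c1ccc(OCc2ccccc2)c(OCc2ccccc2)c1)=C\c1c(C=C)c(OCc2ccccc2)c(OCc2ccccc2)cc1[C@H]1Oc2cc(OCc3ccccc3)cc(OCc3ccccc3)c2C[C@H]1OCc1ccccc1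
F5 | step 12 | 5,7,3',4'-tetra-O-benzylepicatechin-3-yl (E)-3-{3,4-bis(benzyloxy)-2-[methoxy(methyl)carbamoyl]-6-[(2R,3R)-3,5,7-tris(benzyloxy)chroman-2-yl]phenyl}-2-(2,2-dimethoxyethyl)acrylate | COC(OC)C/C(C(=O)O[C@@H]1Cc2c(OCc3ccccc3)cc(OCc3ccccc3)cc2O[C@@H]1c1ccc(OCc2ccccc2)c(OCc2ccccc2)c1)=C\c1c(C(=O)N(C)OC)c(OCc2ccccc2)c(OCc2ccccc2)cc1[C@H]1Oc2cc(OCc3ccccc3)cc(OCc3ccccc3)c2C[C@H]1OCc1ccccc1
F6 | step 11 | 4,4-dimethoxybutanoic acid | COC(OC)CCC(O)=O
F7 | step 11 | 5,7,3',4'-tetra-O-benzylepicatechin-3-yl 4,4-dimethoxybutanoate | COC(OC)CCC(=O)O[C@@H]1Cc2c(OCc3ccccc3)cc(OCc3ccccc3)cc2O[C@@H]1c1ccc(OCc2ccccc2)c(OCc2ccccc2)c1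
F8 | step 11 | 5,7,3',4'-tetra-O-benzylepicatechin-3-yl 3-{3,4-bis(benzyloxy)-2-(triflyloxy)-6-[(2R,3R)-3,5,7-tris(benzyloxy)chroman-2-yl]phenyl}-2-(2,2-dimethoxyethyl)-3-hydroxypropanoate (diastereomers at the two new carbons) | COC(OC)CC(C(=O)O[C@@H]1Cc2c(OCc3ccccc3)cc(OCc3ccccc3)cc2O[C@@H]1c1ccc(OCc2ccccc2)c(OCc2ccccc2)c1)C(O)c1c(OS(=O)(=O)C(F)(F)F)c(OCc2ccccc2)c(OCc2ccccc2)cc1[C@H]1Oc2cc(OCc3ccccc3)cc(OCc3ccccc3)c2C[C@H]1OCc1ccccc1
F9 | step 4 | 3'-O-pivaloyl-3,5,7,5'-tetra-O-benzylepigallocatechin | O(Cc1ccccc1)[C@@H]1Cc2c(OCc3ccccc3)cc(OCc3ccccc3)cc2O[C@@H]1c1cc(OCc2ccccc2)c(O)c(OC(=O)C(C)(C)C)c1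
F10 | step 4 | 3'-O-pivaloyl-3,5,7,4',5'-penta-O-benzylepigallocatechin | O(Cc1ccccc1)[C@@H]1Cc2c(OCc3ccccc3)cc(OCc3ccccc3)cc2O[C@@H]1c1cc(OCc2ccccc2)c(OCc2ccccc2)c(OC(=O)C(C)(C)C)c1
F11 | step 4 | 3,5,7,4',5'-penta-O-benzylepigallocatechin (free 3'-hydroxyl) | O(Cc1ccccc1)[C@@H]1Cc2c(OCc3ccccc3)cc(OCc3ccccc3)cc2O[C@@H]1c1cc(OCc2ccccc2)c(OCc2ccccc2)c(O)c1
A1 | alternative 1 | methyl 3,4,6-tris(benzyloxy)-1-[5,7-bis(benzyloxy)-2H-chromen-2-yl]-5-oxo-5H-benzo[7]annulene-8-carboxylate (racemic) | COC(=O)C1=Cc2c(C3C=Cc4c(OCc5ccccc5)cc(OCc5ccccc5)cc4O3)cc(OCc3ccccc3)c(OCc3ccccc3)c2C(=O)C(OCc2ccccc2)=C1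
A2 | alternative 1 | methyl 3,4,6-tris(benzyloxy)-5-oxo-1-[(E)-3-oxoprop-1-enyl]-5H-benzo[7]annulene-8-carboxylate | COC(=O)C1=Cc2c(/C=C/C=O)cc(OCc3ccccc3)c(OCc3ccccc3)c2C(=O)C(OCc2ccccc2)=C1
A3 | alternative 1 | 3,5-bis(benzyloxy)-2-(trimethylsilyl)phenyl trifluoromethanesulfonate | C[Si](C)(C)c1c(OS(=O)(=O)C(F)(F)F)cc(OCc2ccccc2)cc1OCc1ccccc1
A4 | alternative 2 | deca-O-benzyl ether of the target (tropolone hydroxyl also benzylated) | O=C1C(OCc2ccccc2)=CC(C(=O)O[C@@H]2Cc3c(OCc4ccccc4)cc(OCc4ccccc4)cc3O[C@@H]2c2ccc(OCc3ccccc3)c(OCc3ccccc3)c2)=Cc2c([C@H]3Oc4cc(OCc5ccccc5)cc(OCc5ccccc5)c4C[C@H]3OCc3ccccc3)cc(OCc3ccccc3)c(OCc3ccccc3)c12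
A5 | alternative 2 | 3,4,6-tris(benzyloxy)-8-bromo-1-[(2R,3R)-3,5,7-tris(benzyloxy)chroman-2-yl]-5H-benzo[7]annulen-5-one | O=C1C(OCc2ccccc2)=CC(Br)=Cc2c([C@H]3Oc4cc(OCc5ccccc5)cc(OCc5ccccc5)c4C[C@H]3OCc3ccccc3)cc(OCc3ccccc3)c(OCc3ccccc3)c12
A6 | alternative 3 | ethyl 1-bromo-3,4-bis(benzyloxy)-6-methoxy-5-oxo-5H-benzo[7]annulene-8-carboxylate | CCOC(=O)C1=Cc2c(Br)cc(OCc3ccccc3)c(OCc3ccccc3)c2C(=O)C(OC)=C1
A7 | alternative 3 | 5-bromo-7,8-bis(benzyloxy)-2,2-dimethoxynaphthalen-1(2H)-one | COC1(OC)C=Cc2c(Br)cc(OCc3ccccc3)c(OCc3ccccc3)c2C1=O
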